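**Assumption:** Kuwanon B has no stereocentres (the SMILES is achiral), so no enantiocontrol is needed. The only stereocentre in the route (C2 of 8) is racemic and is destroyed in step 4.

## Retrosynthetic overview

1. Kuwanon B (11) ⇐ its 2'-O-MOM ether 10 by acetal cleavage.
2. 10 ⇐ phloroglucinol (9) + α-prenyl β-ketoester 8, by a one-pot thermal C-acylation/cyclodehydration that differentiates the three equivalent positions of phloroglucinol and delivers the C ring, C2-aryl, C3-prenyl and 5,7-(OH)2 together.
3. 8 ⇐ MOM-protected acetylchromene 5 by carbethoxylation and C-prenylation in one flask.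
4. 5 ⇐ 2,4-dihydroxyacetophenone (1) + prenal (2), by chromene annulation through a transient dearomatised o-quinone methide.
5. Ring order: the B-ring 2H-pyran (chromene) first, the γ-pyranone C ring (fused to the phloroglucinol-derived A ring) last.

## Route

**Step 1**
Reactants: 1, 2,4-dihydroxyacetophenone; 2, 3-methylbut-2-enal (prenal)
Product: 3, 1-(5-hydroxy-2,2-dimethyl-2H-chromen-6-yl)ethan-1-one
Conditions: 2 (2 equiv), pyridine, 140 °C (sealed tube), 18 h
Reagents that add atoms: 3-methylbut-2-enal, CC(C)=CC=O
Why: Base-mediated Knoevenagel-type condensation at C3 (between the two OH groups) gives a dearomatised o-quinone methide that closes by oxa-6π electrocyclisation; the acetyl-chelated 2-OH stays free, so the 4-O becomes the pyran oxygen (angular chromene).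

**Step 2**
Reactants: 3; 4, chloromethyl methyl ether (MOMCl)
Product: 5, 1-[5-(methoxymethoxy)-2,2-dimethyl-2H-chromen-6-yl]ethan-1-one
Conditions: NaH (1.3 equiv), MOMCl (1.3 equiv), DMF, 0 °C → rt
Reagents that add atoms: MOMCl, COCCl
Why: Williamson-type O-alkylation of the sodium phenoxide, which overrides the intramolecular H-bond; the phenol must be masked because a free ortho-OH would lactonise the β-ketoester of step 3 to a 4-hydroxycoumarin.

**Step 3**
Reactants: 5; 6, diethyl carbonate; 7, prenyl bromide (1-bromo-3-methylbut-2-ene)
Product: 8, ethyl 2-{[5-(methoxymethoxy)-2,2-dimethyl-2H-chromen-6-yl]carbonyl}-5-methylhex-4-enoate (racemic)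
Conditions: NaH (2.2 equiv), (EtO)2CO (3 equiv), THF, reflux, 3 h; then AcOH (1.2 equiv, neutralises NaOEt and excess NaH), prenyl bromide (1.1 equiv), DMF, 0 °C → rt
Reagents that add atoms: diethyl carbonate, CCOC(=O)OCC; prenyl bromide, CC(C)=CCBr
Why: Claisen condensation of the methyl ketone enolate with diethyl carbonate gives the stabilised sodium β-ketoester enolate, which is C-alkylated in situ by the soft allylic bromide (SN2); MOM and chromene are inert to base.

**Step 4 (key step)**
Reactants: 8; 9, phloroglucinol (benzene-1,3,5-triol, anhydrous)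
Product: 10, 5,7-dihydroxy-2-[5-(methoxymethoxy)-2,2-dimethyl-2H-chromen-6-yl]-3-(3-methylbut-2-en-1-yl)-4H-chromen-4-one
Conditions: 9 (2.5 equiv), neat melt, 235–240 °C (microwave), 10–15 min, N2 sweep (−EtOH, −H2O)
Reagents that add atoms: phloroglucinol, Oc1cc(O)cc(O)c1
Why: Mentzer-type thermal pyrone annulation, here extended to an α-prenyl, ortho-alkoxy aroylacetate: thermal loss of EtOH gives the aroyl(prenyl)ketene, which C-acylates one of the three equivalent carbons of phloroglucinol, and the resulting 1,3-diketone cyclodehydrates through the adjacent OH onto the aroyl carbonyl; acid-free conditions avoid the Pechmann coumarin and only the A ring carries a free OH, so the regiochemistry is unambiguous.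

**Step 5**
Reactants: 10
Product: 11, Kuwanon B, 5,7-dihydroxy-2-(5-hydroxy-2,2-dimethyl-2H-chromen-6-yl)-3-(3-methylbut-2-en-1-yl)-4H-chromen-4-one
Conditions: 3 M aq. HCl/MeOH (1:4), 50 °C, 1–2 h
Reagents that add atoms: none
Why: Acid-catalysed acetal (MOM) cleavage; the prenyl and 2,2-dimethylchromene olefins tolerate brief dilute HCl/MeOH, and cyclisation of the 3-prenyl group onto the 2'-OH would need an eight-membered ring, so it does not compete.

## Compound list

1 | 2,4-dihydroxyacetophenone | CC(=O)c1ccc(O)cc1O | starting material
2 | 3-methylbut-2-enal (prenal) | CC(C)=CC=O | starting material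
3 | 1-(5-hydroxy-2,2-dimethyl-2H-chromen-6-yl)ethan-1-one | CC(=O)c1ccc2OC(C)(C)C=Cc2c1O | intermediate
4 | chloromethyl methyl ether | COCCl | starting material
5 | 1-[5-(methoxymethoxy)-2,2-dimethyl-2H-chromen-6-yl]ethan-1-one | CC(=O)c1ccc2OC(C)(C)C=Cc2c1OCOC | intermediate
6 | diethyl carbonate | CCOC(=O)OCC | starting material
7 | prenyl bromide | CC(C)=CCBr | starting material
8 | ethyl 2-{[5-(methoxymethoxy)-2,2-dimethyl-2H-chromen-6-yl]carbonyl}-5-methylhex-4-enoate (racemic) | CCOC(=O)C(CC=C(C)C)C(=O)c1ccc2OC(C)(C)C=Cc2c1OCOC | intermediate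
9 | phloroglucinol | Oc1cc(O)cc(O)c1 | starting material
10 | 5,7-dihydroxy-2-[5-(methoxymethoxy)-2,2-dimethyl-2H-chromen-6-yl]-3-(3-methylbut-2-en-1-yl)-4H-chromen-4-one | CC(C)=CCc1c(-c2ccc3OC(C)(C)C=Cc3c2OCOC)oc2cc(O)cc(O)c2c1=O | intermediate
11 | Kuwanon B | CC(C)=CCc1c(-c2ccc3c(c2O)C=CC(C)(C)O3)oc2cc(O)cc(O)c2c1=O | target

## Summary

Total steps: 5. Longest linear sequence: 5 (1 → 3 → 5 → 8 → 10 → 11; phloroglucinol enters at step 4).

Steps most likely to fail:

1. **Step 4 (thermal annulation).** The risks are MOM loss or participation before C-acylation (giving the 3-prenyl-4-hydroxycoumarin), ketonic cleavage/decarboxylation of 8 by the water released, and bis-acylation of phloroglucinol.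
 Fallback: abandon the thermal ketene route and build the diketone under basic conditions by a Baker–Venkataraman sequence. Esterify 2-hydroxy-4,6-bis(methoxymethoxy)acetophenone with 5-(methoxymethoxy)-2,2-dimethyl-2H-chromene-6-carboxylic acid, perform the O→C acyl shift (KOH/pyridine or LiHMDS), C-prenylate the 1,3-diketone (K2CO3, prenyl bromide), then use HCl/MeOH for cyclodehydration and global MOM removal.

2. **Step 3 (one-flask carbethoxylation/prenylation).** The risks are incomplete alkylation, O- or di-prenylation, and retro-Claisen.
 Fallback: form the C–C bond with the prenyl already in place by a Masamune–Brooks decarboxylative acylation. React the acyl imidazolide of 5-(methoxymethoxy)-2,2-dimethyl-2H-chromene-6-carboxylic acid (from methyl 2,4-dihydroxybenzoate by the step 1–2 chemistry, then saponification) with potassium ethyl 2-prenylmalonate (MgCl2, Et3N) to give 8 directly.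

3. **Step 5 (acidic MOM removal).** The risk is acid-mediated hydration or cyclisation of the prenyl or chromene olefins.
 Fallback: avoid acid entirely by carrying the 2'-oxygen as a methyl ether from step 2 (MeI, K2CO3). This is also inert in the step 4 melt. Unmask it last by nucleophilic SN2 demethylation (NaSEt, DMF, 120 °C).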